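**Plan**
- The target is (3R)-3,7,2',4'-tetrahydroxy-6,8-diprenylisoflavanone; the last retrosynthetic cut removes three O-allyl groups (O7, O2', O4').
- Ring C is then cut at O1–C2 and C3–C4 together. The C4 ketone next to the C3 tertiary carbinol is an acyloin, and C2 is a methylene on the ring A phenol oxygen O1, so ring C = salicylaldehyde of ring A (C4 as acyl anion) + phenacyl bromide of ring B (C2 and C3 both electrophilic).
- Ring A piece: 2,4-dihydroxybenzaldehyde, diiodination at C3/C5, double Stille prenylation, 4-O-allylation. Ring B piece: 2',4'-dihydroxyacetophenone, bis-allylation, α-bromination.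
- Forward order: rings A and B are bought as arenes and decorated; ring C arises last, in one flask, by O-alkylation followed by a carbene-catalysed crossed benzoin; deallylation ends the route.
- Stereochemistry: the only stereocentre, C3 (R), is set by the chiral triazolylidene in the benzoin step and, being quaternary, cannot epimerise afterwards.

Key step: step 6

Assumption: the (5aR,10bS) antipode of the aminoindanol-derived triazolium salt is taken as the one that leads to the (R)-carbinol; the sense of induction is to be confirmed on the first run, and the (5aS,10bR) salt, equally available, is used instead if the opposite sense is found.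

**Step 1**
Reactants: 1 2,4-dihydroxybenzaldehyde; 2 N-iodosuccinimide
Product: 3 2,4-dihydroxy-3,5-diiodobenzaldehyde
Conditions: NIS (2.2 equiv), AcOH, rt, dark
Reagents that add atoms: N-iodosuccinimide (2), O=C1CCC(=O)N1I
Why: Electrophilic aromatic iodination should go only to C3 and C5, which are ortho/para to both hydroxyl groups, while C6 is meta to both and ortho to the formyl group.

**Step 2**
Reactants: 3 2,4-dihydroxy-3,5-diiodobenzaldehyde; 4 tributyl(3-methylbut-2-en-1-yl)stannane
Product: 5 2,4-dihydroxy-3,5-bis(3-methylbut-2-en-1-yl)benzaldehyde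
Conditions: 4 (3 equiv), Pd(PPh3)4 (10 mol%), DMF, 90 °C, degassed
Reagents that add atoms: tributyl(3-methylbut-2-en-1-yl)stannane (4), CCCC[Sn](CCCC)(CCCC)CC=C(C)C
Why: Twofold Stille coupling, in which zerovalent palladium inserts into each C–I bond and the prenyl group is transferred with C–C bond formation at its unsubstituted terminus, should give the linear prenyl groups at C3 and C5.

**Step 3**
Reactants: 5 2,4-dihydroxy-3,5-bis(3-methylbut-2-en-1-yl)benzaldehyde; 6 allyl bromide
Product: 7 2-hydroxy-3,5-bis(3-methylbut-2-en-1-yl)-4-(prop-2-en-1-yloxy)benzaldehyde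
Conditions: allyl bromide (1.05 equiv), K2CO3 (1.1 equiv), acetone, rt
Reagents that add atoms: allyl bromide (6), C=CCBr
Why: Williamson etherification should take the 4-OH, which is the more acidic phenol (para to the formyl group), while the 2-OH stays locked in its hydrogen bond to the aldehyde.

**Step 4**
Reactants: 8 1-(2,4-dihydroxyphenyl)ethan-1-one; 6 allyl bromide
Product: 9 1-[2,4-bis(prop-2-en-1-yloxy)phenyl]ethan-1-one
Conditions: allyl bromide (2.5 equiv), K2CO3 (3 equiv), DMF, 60 °C
Reagents that add atoms: allyl bromide (6), C=CCBr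
Why: Twofold Williamson etherification, with heating in DMF to overcome the chelated 2-OH, should cap both phenols so that the later bromoketone cannot close to a benzofuranone.

**Step 5**
Reactants: 9 1-[2,4-bis(prop-2-en-1-yloxy)phenyl]ethan-1-one; 10 chlorotrimethylsilane; 11 N-bromosuccinimide
Product: 13 2-bromo-1-[2,4-bis(prop-2-en-1-yloxy)phenyl]ethan-1-one, via silyl enol ether 12 (not isolated)
Conditions: LiN(SiMe3)2, THF, −78 °C; Me3SiCl; then NBS, −78 → 0 °C
Reagents that add atoms: N-bromosuccinimide (11), O=C1CCC(=O)N1Br; chlorotrimethylsilane (10), C[Si](C)(C)Cl (its silicon stays only in 12)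
Why: Bromination of the enol silane derived from the lithium enolate is regiospecific for the α-carbon and should be much faster than attack of NBS on the allyl alkenes or the dialkoxyarene, which direct bromination of the ketone would not guarantee.

**Step 6**
Reactants: 7 2-hydroxy-3,5-bis(3-methylbut-2-en-1-yl)-4-(prop-2-en-1-yloxy)benzaldehyde; 13 2-bromo-1-[2,4-bis(prop-2-en-1-yloxy)phenyl]ethan-1-one
Product: 15 (3R)-3-[2,4-bis(prop-2-en-1-yloxy)phenyl]-3-hydroxy-6,8-bis(3-methylbut-2-en-1-yl)-7-(prop-2-en-1-yloxy)-2,3-dihydro-4H-chromen-4-one, via keto aldehyde 14 (not isolated)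
Conditions: Cs2CO3 (1.2 equiv), THF, rt to 40 °C until 7 is consumed; then, same flask, (5aR,10bS)-2-(pentafluorophenyl)-5a,10b-dihydro-4H,6H-indeno[2,1-b][1,2,4]triazolo[4,3-d][1,4]oxazin-2-ium tetrafluoroborate (15 mol%), rt
Reagents that add atoms: none
Why: The caesium phenoxide of 7 displaces bromide from 13 (Williamson reaction, O1–C2 bond) to give 14, whose aldehyde then adds the triazolylidene freed by the remaining carbonate; the resulting Breslow intermediate attacks the tethered aryl ketone and, after proton transfer, releases the carbene (C4–C3 bond and the tertiary carbinol). The closest known reaction type is the carbene-catalysed intramolecular crossed aldehyde–ketone benzoin reaction of 2-(2-aryl-2-oxoethoxy)benzaldehydes to 3-aryl-3-hydroxychroman-4-ones, here run in the same flask as the ether formation. Ring C closes in a 6-exo-trig mode, the acyl anion carbon on ring A attacking the ketone carbonyl that lies outside the forming ring. The C3 stereocentre is controlled by the catalyst: the indane wall of the triazolylidene shields one face of the hydrogen-bonded enaminol–ketone array, so that addition to the Si face of the ketone (O > CH2O > aryl) should give the (R)-carbinol, which has no α-hydrogen and cannot epimerise later. The step needs the crossed benzoin to beat the base-mediated intramolecular aldol condensation of the aryloxymethyl ketone (benzofuran formation) and aldehyde homo-coupling; the weak heterogeneous base, room temperature, the six-membered transition state and the fact that only the aldehyde can form a Breslow intermediate should secure this, and adding the catalyst only after 13 is consumed keeps the carbene from being alkylated.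

**Step 7**
Reactants: 15 (3R)-3-[2,4-bis(prop-2-en-1-yloxy)phenyl]-3-hydroxy-6,8-bis(3-methylbut-2-en-1-yl)-7-(prop-2-en-1-yloxy)-2,3-dihydro-4H-chromen-4-one
Product: 16 (3R)-3-(2,4-dihydroxyphenyl)-3,7-dihydroxy-6,8-bis(3-methylbut-2-en-1-yl)-2,3-dihydro-4H-chromen-4-one
Conditions: Pd(PPh3)4 (10 mol%), morpholine (10 equiv), THF, rt, degassed; dilute citric acid work-up
Reagents that add atoms: none
Why: Tsuji–Trost deallylation, in which zerovalent palladium ionises the three aryl allyl ethers to π-allyl complexes that morpholine captures, should free the phenols under near-neutral conditions that leave the C-prenyl groups, the α-ketol and the C3 stereocentre untouched.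

**Compound list**
1 | 2,4-dihydroxybenzaldehyde | O=Cc1ccc(O)cc1O | starting material
2 | N-iodosuccinimide | O=C1CCC(=O)N1I | starting material
3 | 2,4-dihydroxy-3,5-diiodobenzaldehyde | O=Cc1cc(I)c(O)c(I)c1O | intermediate
4 | tributyl(3-methylbut-2-en-1-yl)stannane | CCCC[Sn](CCCC)(CCCC)CC=C(C)C | starting material
5 | 2,4-dihydroxy-3,5-bis(3-methylbut-2-en-1-yl)benzaldehyde | CC(C)=CCc1cc(C=O)c(O)c(CC=C(C)C)c1O | intermediate
6 | allyl bromide (3-bromoprop-1-ene) | C=CCBr | starting material
7 | 2-hydroxy-3,5-bis(3-methylbut-2-en-1-yl)-4-(prop-2-en-1-yloxy)benzaldehyde | C=CCOc1c(CC=C(C)C)cc(C=O)c(O)c1CC=C(C)C | intermediate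
8 | 1-(2,4-dihydroxyphenyl)ethan-1-one | CC(=O)c1ccc(O)cc1O | starting material
9 | 1-[2,4-bis(prop-2-en-1-yloxy)phenyl]ethan-1-one | CC(=O)c1ccc(OCC=C)cc1OCC=C | intermediate
10 | chlorotrimethylsilane | C[Si](C)(C)Cl | starting material
11 | N-bromosuccinimide | O=C1CCC(=O)N1Br | starting material
12 | ({1-[2,4-bis(prop-2-en-1-yloxy)phenyl]ethenyl}oxy)(trimethyl)silane, formed in the flask | C=C(O[Si](C)(C)C)c1ccc(OCC=C)cc1OCC=C | intermediate
13 | 2-bromo-1-[2,4-bis(prop-2-en-1-yloxy)phenyl]ethan-1-one | O=C(CBr)c1ccc(OCC=C)cc1OCC=C | intermediate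
14 | 2-{2-[2,4-bis(prop-2-en-1-yloxy)phenyl]-2-oxoethoxy}-3,5-bis(3-methylbut-2-en-1-yl)-4-(prop-2-en-1-yloxy)benzaldehyde, formed in the flask | C=CCOc1c(CC=C(C)C)cc(C=O)c(OCC(=O)c2ccc(OCC=C)cc2OCC=C)c1CC=C(C)C | intermediate
15 | (3R)-3-[2,4-bis(prop-2-en-1-yloxy)phenyl]-3-hydroxy-6,8-bis(3-methylbut-2-en-1-yl)-7-(prop-2-en-1-yloxy)-2,3-dihydro-4H-chromen-4-one | CC(C)=CCc1cc2c(c(CC=C(C)C)c1OCC=C)OC[C@](O)(c1ccc(OCC=C)cc1OCC=C)C2=O | intermediate
16 | (3R)-3-(2,4-dihydroxyphenyl)-3,7-dihydroxy-6,8-bis(3-methylbut-2-en-1-yl)-2,3-dihydro-4H-chromen-4-one | CC(C)=CCc1cc2c(c(CC=C(C)C)c1O)OC[C@](O)(c1ccc(O)cc1O)C2=O | target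

**Totals**
Total step count: 7. Longest linear sequence: 5 steps (steps 1, 2, 3, 6, 7); steps 4 and 5 form the second branch.

**Steps most likely to fail**

1. Step 6. The base-mediated intramolecular aldol condensation of the aryloxymethyl ketone onto the aldehyde may outrun carbene addition, the attack on the hindered, electron-rich 2,4-dialkoxyaryl ketone may be slow, and the facial discrimination may be insufficient. The fallback replaces the carbene umpolung by a reductive ketyl coupling and sets out from 7 and 13. These are joined without catalyst (K2CO3, acetone, rt) and keto aldehyde 14 is isolated. SmI2 (2.5 equiv) in THF–t-BuOH at −78 °C should then close ring C by pinacol coupling to racemic 3-[2,4-bis(prop-2-en-1-yloxy)phenyl]-6,8-bis(3-methylbut-2-en-1-yl)-7-(prop-2-en-1-yloxy)-3,4-dihydro-2H-chromene-3,4-diol F1, as a diastereomer mixture in which the cis-diol is expected to prevail. Parikh–Doering oxidation (SO3·pyridine, DMSO, Et3N, 0 °C), which does not cleave glycols and spares the tertiary carbinol and the alkenes, should give racemic 3-[2,4-bis(prop-2-en-1-yloxy)phenyl]-3-hydroxy-6,8-bis(3-methylbut-2-en-1-yl)-7-(prop-2-en-1-yloxy)-2,3-dihydro-4H-chromen-4-one F2. The enantiomers are separated by preparative chromatography on a chiral stationary phase, and the (R)-enantiomer is 15, where the fallback rejoins the route.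

2. Step 2. The prenyl transfer may proceed with allyl transposition (1,1-dimethylallyl in place of prenyl), the acidic iodophenol may protonate the stannane, the C–I bonds may be reduced, or the aldehyde may be allylated. The fallback builds the side chains without any cross-coupling, sets out from 1 and comes back at 5. Selective O-allylation (allyl bromide, K2CO3, acetone) should give 2-hydroxy-4-(prop-2-en-1-yloxy)benzaldehyde F3. Aromatic Claisen rearrangement (N,N-diethylaniline, 190 °C) should give 2,4-dihydroxy-3-(prop-2-en-1-yl)benzaldehyde F4; any 5-allyl isomer is carried along, because the second cycle fills the other ortho position and converges on the same product. A second O-allylation should give 2-hydroxy-3-(prop-2-en-1-yl)-4-(prop-2-en-1-yloxy)benzaldehyde F5, and a second Claisen rearrangement 2,4-dihydroxy-3,5-bis(prop-2-en-1-yl)benzaldehyde F6. Cross-metathesis of F6 with excess 2-methylbut-2-ene (second-generation Grubbs catalyst RuCl2(=CHPh)(H2IMes)(PCy3), CH2Cl2, 40 °C) should then give 5.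

3. Step 7. The π-allyl palladium intermediates may C-allylate the liberated electron-rich resorcinol ring B or ring A, cleavage of the ring A ether flanked by two prenyl groups may stay incomplete, and the free polyphenol α-ketol may degrade in the amine medium. The fallback avoids π-allyl species altogether, sets out from 15 and comes back at 16. Isomerisation with [Ir(cod)(PMePh2)2]PF6 (activated with H2, then purged; THF, rt), which acts on the terminal allyl ethers and not on the trisubstituted prenyl alkenes, should give (3R)-3-{2,4-bis[(1E)-prop-1-en-1-yloxy]phenyl}-3-hydroxy-6,8-bis(3-methylbut-2-en-1-yl)-7-[(1E)-prop-1-en-1-yloxy]-2,3-dihydro-4H-chromen-4-one F7. Hydrolysis of the three enol ethers with 0.5 M HCl in acetone–water at rt should then give 16.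

**Further compounds**
F1 | step 6 | 3-[2,4-bis(prop-2-en-1-yloxy)phenyl]-6,8-bis(3-methylbut-2-en-1-yl)-7-(prop-2-en-1-yloxy)-3,4-dihydro-2H-chromene-3,4-diol (racemic, diastereomer mixture, no configuration specified) | CC(C)=CCc1cc2c(c(CC=C(C)C)c1OCC=C)OCC(O)(c1ccc(OCC=C)cc1OCC=C)C2O
F2 | step 6 | racemic 3-[2,4-bis(prop-2-en-1-yloxy)phenyl]-3-hydroxy-6,8-bis(3-methylbut-2-en-1-yl)-7-(prop-2-en-1-yloxy)-2,3-dihydro-4H-chromen-4-one | CC(C)=CCc1cc2c(c(CC=C(C)C)c1OCC=C)OCC(O)(c1ccc(OCC=C)cc1OCC=C)C2=O
F3 | step 2 | 2-hydroxy-4-(prop-2-en-1-yloxy)benzaldehyde | C=CCOc1ccc(C=O)c(O)c1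
F4 | step 2 | 2,4-dihydroxy-3-(prop-2-en-1-yl)benzaldehyde | C=CCc1c(O)ccc(C=O)c1O
F5 | step 2 | 2-hydroxy-3-(prop-2-en-1-yl)-4-(prop-2-en-1-yloxy)benzaldehyde | C=CCOc1ccc(C=O)c(O)c1CC=C
F6 | step 2 | 2,4-dihydroxy-3,5-bis(prop-2-en-1-yl)benzaldehyde | C=CCc1cc(C=O)c(O)c(CC=C)c1O
F7 | step 7 | (3R)-3-{2,4-bis[(1E)-prop-1-en-1-yloxy]phenyl}-3-hydroxy-6,8-bis(3-methylbut-2-en-1-yl)-7-[(1E)-prop-1-en-1-yloxy]-2,3-dihydro-4H-chromen-4-one | CC(C)=CCc1cc2c(c(CC=C(C)C)c1O/C=C/C)OC[C@](O)(c1ccc(O/C=C/C)cc1O/C=C/C)C2=O
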